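**Assumption:** the target has no stereocentre and is achiral, so "single enantiomer" does not apply. The only stereochemical elements are the 2E and 6E alkenes. Both are bought in with (E,E)-farnesol and are never touched.

## Retrosynthetic overview
1. The γ-lactone is the only ring made and is formed last, from a methyl 2-formyl-3-hydroxybenzoate by aldehyde reduction and spontaneous lactonisation.
2. The formyl carbon (future C3) comes from phenol-directed ortho-formylation of a monophenol. Only one ortho position is free, which fixes the 4-OH/3-CH2 relationship.
3. The aryl–O–allyl bond comes from a regioselective Mitsunobu etherification. The more acidic para-OH of methyl 3-O-methylgallate couples with the primary allylic OH of "farnesol hydrate" diol.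
4. The diol comes from (E,E)-farnesol by terminal-selective bromohydrin formation followed by hydride reduction.
5. Ring order: the benzene ring is purchased and the lactone closes in the final step.

## Route

**Step 1**
Reactants: 1, (2E,6E)-farnesol
Product: 2, (2E,6E)-farnesyl acetate
Conditions: Ac2O, Et3N, DMAP (cat.), CH2Cl2, 0 °C to rt
Reagents that add atoms: acetic anhydride, CC(=O)OC(C)=O
Why: DMAP-catalysed acylation. The acetate electronically deactivates the 2,3-alkene for the next step, and neither alkene geometry is affected.

**Step 2**
Reactants: 2, (2E,6E)-farnesyl acetate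
Product: 3, (2E,6E)-10-bromo-11-hydroxy-3,7,11-trimethyldodeca-2,6-dien-1-yl acetate (racemic at C10)
Conditions: NBS (1.1 equiv), t-BuOH/H2O (or THF/H2O), 0–10 °C
Reagents that add atoms: N-bromosuccinimide, O=C1CCC(=O)N1Br; water, O
Why: van Tamelen terminal-selective bromohydrin formation. In aqueous medium the exposed isopropylidene alkene reacts first and water opens the bromonium ion at the tertiary carbon (Markovnikov). The racemic C10 centre is erased in step 3.

**Step 3**
Reactants: 3, bromohydrin acetate
Product: 4, (2E,6E)-3,7,11-trimethyldodeca-2,6-diene-1,11-diol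
Conditions: LiAlH4 (4 equiv), THF, 0 °C to reflux; Rochelle salt work-up
Reagents that add atoms: none
Why: One-pot hydride reduction. The alkoxide closes to the 10,11-epoxide, hydride opens it by SN2 at the less substituted C10 to leave the tertiary alcohol, and the acetate is cleaved reductively at the same time. The isolated trisubstituted alkenes are inert.

**Step 4**
Reactants: 4, diol; 5, methyl 3,4-dihydroxy-5-methoxybenzoate (methyl 3-O-methylgallate, 1.2 equiv)
Product: 6, methyl 3-hydroxy-4-{[(2E,6E)-11-hydroxy-3,7,11-trimethyldodeca-2,6-dien-1-yl]oxy}-5-methoxybenzoate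
Conditions: PPh3, DIAD (1.2 equiv each), THF, 0 °C to rt
Reagents that add atoms: none (both partners are numbered reactants; water is lost)
Why: Regioselective Mitsunobu etherification. Only the primary allylic OH forms the oxyphosphonium (the tertiary OH is inert), and only the more acidic phenol para to the ester is deprotonated and alkylated. Substitution is SN2 at CH2, so the 2E geometry is retained.

**Step 5**
Reactants: 6, monophenol ether
Product: 7, methyl 2-formyl-3-hydroxy-4-{[(2E,6E)-11-hydroxy-3,7,11-trimethyldodeca-2,6-dien-1-yl]oxy}-5-methoxybenzoate
Conditions: anhydrous MgCl2 (3 equiv), Et3N (6 equiv), (CH2O)n (10 equiv), THF or MeCN, reflux; cold 5% citric acid work-up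
Reagents that add atoms: paraformaldehyde (as formaldehyde), C=O
Why: Casnati–Skattebøl ortho-formylation. The magnesium phenoxide delivers formaldehyde only to the ortho carbon, and C2 (also para to OMe) is the sole free ortho site, so C6 is not attacked. Any hydroxymethyl intermediate that lactonises before oxidation is already 8 and passes unchanged through step 6.

**Step 6**
Reactants: 7, formyl ester
Product: 8, farnesylemefuranone E
Conditions: NaBH4 (1.5 equiv), MeOH/THF, 0 °C; then aq. citric acid to pH ~5, rt
Reagents that add atoms: none (MeOH is lost)
Why: Chemoselective aldehyde reduction followed by spontaneous 5-exo-trig lactonisation (phthalide formation) of the benzylic alcohol onto the adjacent methyl ester. The ester/lactone, alkenes, allyl aryl ether and tertiary alcohol all survive.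

## Compound list
| No. | Name | SMILES | Role |
|---|---|---|---|
| 1 | (2E,6E)-farnesol | CC(C)=CCC/C(C)=C/CC/C(C)=C/CO | starting material |
| 2 | (2E,6E)-farnesyl acetate | CC(C)=CCC/C(C)=C/CC/C(C)=C/COC(C)=O | intermediate |
| 3 | (2E,6E)-10-bromo-11-hydroxy-3,7,11-trimethyldodeca-2,6-dienyl acetate (racemic) | CC(C)(O)C(Br)CC/C(C)=C/CC/C(C)=C/COC(C)=O | intermediate |
| 4 | (2E,6E)-3,7,11-trimethyldodeca-2,6-diene-1,11-diol | CC(C)(O)CCC/C(C)=C/CC/C(C)=C/CO | intermediate |
| 5 | methyl 3,4-dihydroxy-5-methoxybenzoate | COC(=O)c1cc(O)c(O)c(OC)c1 | starting material |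
| 6 | methyl 3-hydroxy-4-[(2E,6E)-11-hydroxy-3,7,11-trimethyldodeca-2,6-dienyloxy]-5-methoxybenzoate | COC(=O)c1cc(O)c(OC/C=C(\C)CC/C=C(\C)CCCC(C)(C)O)c(OC)c1 | intermediate |
| 7 | methyl 2-formyl-3-hydroxy-4-[(2E,6E)-11-hydroxy-3,7,11-trimethyldodeca-2,6-dienyloxy]-5-methoxybenzoate | COC(=O)c1cc(OC)c(OC/C=C(\C)CC/C=C(\C)CCCC(C)(C)O)c(O)c1C=O | intermediate |
| 8 | farnesylemefuranone E, 4-hydroxy-5-[(2E,6E)-11-hydroxy-3,7,11-trimethyldodeca-2,6-dienyloxy]-6-methoxyisobenzofuran-1(3H)-one | COc1cc2c(c(O)c1OC/C=C(\C)CC/C=C(\C)CCCC(C)(C)O)COC2=O | target |

## Summary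
Total steps: 6.
Longest linear sequence: 6 (1 → 8); compound 5 enters as purchased.

**Steps most likely to fail**
1. **Step 5.** The ortho-formylation occurs at a hindered carbon flanked by the ester and the phenol, on an ester-deactivated ring. Fallback: boronate-templated (Nagata) ortho-hydroxymethylation with PhB(OH)2, (CH2O)n and catalytic EtCO2H to give the 1,3,2-benzodioxaborin. Releasing it with a diol or H2O2 gives the salicyl alcohol, which lactonises directly to 8. This bypasses aldehyde 7 and step 6.
2. **Step 4.** The catechol may give O-3/O-4 mixtures, bis-ether, or a cyclic dioxyphosphorane. Fallback: convert 4 to the primary allylic chloride or bromide (Corey–Kim NCS/Me2S, or CBr4/PPh3; the tertiary OH is untouched). Then run a Williamson alkylation of 5 with a weak base (Li2CO3 or KHCO3, DMF), which ionises only the para-OH.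
3. **Step 3.** The one-pot bromohydrin → epoxide → tertiary alcohol reduction may stall, or may rearrange to the ketone and hence the secondary alcohol. Fallback: radical debromination of 3 (Bu3SnH or (TMS)3SiH, AIBN; the 4-pentenyl-type radical does not cyclise) to the 11-hydroxy acetate. K2CO3/MeOH methanolysis then gives 4.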